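**Plan**
- Retrosynthesis: the O6–MOM bond is cut last. C2–C3 and O1–C2 are then cut together, a (4+1) disconnection into an o-quinone methide (O1, C7a, C3a, C3) and a 3,4,5-trimethoxybenzyl sulfonium ylide (C2). Behind these lie C3–CH3 (Grignard), C5–allyl (Stille) and S–CH2Ar (alkylation).
- Enabling feature: C3 is benzylic and ortho to the ring oxygen, so C3–C3a–C7a–O1 is a masked o-quinone methide. C2 with its aryl group is the only atom missing from the five-membered ring O1–C2–C3–C3a–C7a.
- Forward: the benzene ring is bought. O6 is protected, the allyl chain is joined at C5, the methyl carbon is added at C3 and the benzylic alcohol is made a sulfone. The dihydrofuran ring, the only ring made, closes in the annulation, and deprotection ends the route.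
- Stereochemistry: C2 comes from the twofold-symmetric (2S,5S)-2,5-dimethylthiolane, made from (2R,5R)-hexane-2,5-diol by double inversion, which blocks one face of the ylide. C3 follows from the trans-selective addition and invertive ring closure, and neither centre is touched afterwards.

Key step: step 8

Assumption: the sense of induction is taken from the benzylide epoxidations of 2,5-dimethylthiolane (aryl anti to the ring, electrophile anti to the cis methyl); because aryl outranks C3 at C2, whereas the oxirane carbon outranks phenyl in an epoxide, the (2S,5S)-sulfide is the one expected to give 2S.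

**Step 1**
Reactants: 1 5-bromo-2,4-dihydroxybenzaldehyde
Product: 2 5-bromo-2-hydroxy-4-(methoxymethoxy)benzaldehyde
Conditions: MOMCl (1.1 equiv), K2CO3 (1.2 equiv), acetone, 0 °C to rt
Reagents that add atoms: chloromethyl methyl ether, COCCl
Why: Williamson-type O-alkylation should pick the more acidic 4-hydroxyl para to the formyl group, because the 2-hydroxyl is held in a hydrogen bond to the aldehyde, and no stereocentre is formed.

**Step 2**
Reactants: 2 5-bromo-2-hydroxy-4-(methoxymethoxy)benzaldehyde; 3 allyltributylstannane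
Product: 4 5-allyl-2-hydroxy-4-(methoxymethoxy)benzaldehyde
Conditions: Pd(PPh3)4 (5 mol %), DMF, 90 °C
Reagents that add atoms: none
Why: Migita–Kosugi–Stille coupling of the aryl bromide fixes the allyl group at the future C5 without ambiguity and, unlike an allylboron reagent, the stannane leaves the free aldehyde and phenol untouched under neutral conditions.

**Step 3**
Reactants: 4 5-allyl-2-hydroxy-4-(methoxymethoxy)benzaldehyde
Product: 5 racemic 4-allyl-2-(1-hydroxyethyl)-5-(methoxymethoxy)phenol
Conditions: MeMgBr (2.5 equiv), THF, −78 to 0 °C; then sat aq NH4Cl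
Reagents that add atoms: methylmagnesium bromide, C[Mg]Br
Why: Grignard addition to the aldehyde, after the first equivalent has deprotonated the phenol, gives the secondary benzylic alcohol as a racemate, which suffices because this carbon becomes trigonal in the o-quinone methide.

**Step 4**
Reactants: 5 racemic 4-allyl-2-(1-hydroxyethyl)-5-(methoxymethoxy)phenol
Product: 6 racemic 4-allyl-5-(methoxymethoxy)-2-[1-(4-methylbenzenesulfonyl)ethyl]phenol
Conditions: p-TolSO2H (1.3 equiv), CH2Cl2, 0 °C to rt
Reagents that add atoms: p-toluenesulfinic acid, Cc1ccc(cc1)S(=O)O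
Why: Acid-promoted SN1-type substitution of the doubly activated benzylic alcohol (ortho-hydroxy, para-alkoxy) by sulfinate at sulfur gives the sulfone, the usual base-labile o-quinone methide precursor, at an acidity that should be too weak in an aprotic solvent to cleave the MOM acetal, and the new racemic centre is erased in step 8.

**Step 5**
Reactants: 7 (2R,5R)-hexane-2,5-diol
Product: 8 (2R,5R)-hexane-2,5-diyl dimethanesulfonate
Conditions: MsCl (2.4 equiv), Et3N (3 equiv), CH2Cl2, −20 to 0 °C
Reagents that add atoms: methanesulfonyl chloride, CS(=O)(=O)Cl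
Why: Mesylation of both secondary alcohols takes place at oxygen only, so both carbinol carbons keep their R configuration.

**Step 6**
Reactants: 8 (2R,5R)-hexane-2,5-diyl dimethanesulfonate
Product: 9 (2S,5S)-2,5-dimethylthiolane
Conditions: Na2S·9H2O (1.2 equiv), DMSO, rt
Reagents that add atoms: sodium sulfide, [Na+].[Na+].[S-2]
Why: Twofold SN2 displacement by sulfide, the second one a 5-exo-tet ring closure, inverts both carbons and should give the (2S,5S)-thiolane, as in the established preparation of this sulfide from the diol.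

**Step 7**
Reactants: 9 (2S,5S)-2,5-dimethylthiolane; 10 3,4,5-trimethoxybenzyl bromide
Product: 11 (2S,5S)-2,5-dimethyl-1-(3,4,5-trimethoxybenzyl)thiolan-1-ium trifluoromethanesulfonate
Conditions: LiOTf (3 equiv), CH2Cl2–H2O, rt
Reagents that add atoms: lithium trifluoromethanesulfonate, [Li+].[O-]S(=O)(=O)C(F)(F)F
Why: SN2 S-benzylation of the sulfide, driven forward by exchange of bromide for non-nucleophilic triflate, gives a single sulfonium salt because the two lone pairs of the twofold-symmetric sulfide are equivalent and sulfur is therefore not a stereocentre.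

**Step 8**
Reactants: 6 racemic 4-allyl-5-(methoxymethoxy)-2-[1-(4-methylbenzenesulfonyl)ethyl]phenol; 11 (2S,5S)-2,5-dimethyl-1-(3,4,5-trimethoxybenzyl)thiolan-1-ium trifluoromethanesulfonate
Product: 15 (2S,3S)-5-allyl-6-(methoxymethoxy)-3-methyl-2-(3,4,5-trimethoxyphenyl)-2,3-dihydro-1-benzofuran, via o-quinone methide 12 (not isolated), via sulfonium ylide 13 (not isolated), via phenoxide sulfonium betaine 14 (not isolated)
Conditions: Cs2CO3 (3 equiv), MeCN–CH2Cl2, −20 to 0 °C, 6 added slowly to 11 (1.5 equiv) and base
Reagents that add atoms: none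
Why: Cs2CO3 turns 6 into o-quinone methide 12 by 1,4-elimination of p-toluenesulfinate from the phenoxide and deprotonates 11 to ylide 13; the ylide carbon adds to the exocyclic carbon of 12 (future C3) with rearomatisation to betaine 14, and the phenoxide then displaces the neutral sulfide at the benzylic carbon (future C2), so that C2–C3 and O1–C2 form in one operation. The closest known reaction type is the base-mediated (4+1) annulation of o-quinone methides, released from 2-(1-sulfonylalkyl)phenols, with sulfonium or ammonium ylides to trans-2,3-dihydrobenzofurans. The dihydrofuran ring closes by a 5-exo-tet SN2 displacement with inversion at C2. C2 is controlled by the twofold-symmetric (2S,5S)-thiolane, whose methyl group cis to the ylide carbon blocks one face of the ylide as in sulfide-mediated epoxidation, and C3 is set relative to C2 in the addition through the anti betaine that keeps aryl and methyl apart, which after invertive closure should give the trans (2S,3S) ring. The step needs carbon attack at the methide carbon to outrun dimerisation of 12 and its tautomerisation to a vinylphenol, which rearomatisation as driving force, the cross-conjugated O6 donor that tempers 12 and slow release of 12 into excess ylide at low temperature should secure, while the MOM ether at O6 excludes a para-quinone methide.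

**Step 9**
Reactants: 15 (2S,3S)-5-allyl-6-(methoxymethoxy)-3-methyl-2-(3,4,5-trimethoxyphenyl)-2,3-dihydro-1-benzofuran
Product: 16 (2S,3S)-5-allyl-3-methyl-2-(3,4,5-trimethoxyphenyl)-2,3-dihydro-1-benzofuran-6-ol (CNP0286233.1)
Conditions: HCl (1.25 M in MeOH), 0 °C to rt
Reagents that add atoms: none
Why: Acid-catalysed acetal exchange with methanol removes the MOM group under conditions mild enough to leave the allyl group, the aryl methyl ethers and the benzylic C2–O1 bond, and hence both stereocentres, untouched.

**Compound list**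
1 | 5-bromo-2,4-dihydroxybenzaldehyde | O=Cc1cc(Br)c(O)cc1O | starting material
2 | 5-bromo-2-hydroxy-4-(methoxymethoxy)benzaldehyde | O=Cc1cc(Br)c(OCOC)cc1O | intermediate
3 | allyltributylstannane | C=CC[Sn](CCCC)(CCCC)CCCC | starting material
4 | 5-allyl-2-hydroxy-4-(methoxymethoxy)benzaldehyde | O=Cc1cc(CC=C)c(OCOC)cc1O | intermediate
5 | racemic 4-allyl-2-(1-hydroxyethyl)-5-(methoxymethoxy)phenol | CC(O)c1cc(CC=C)c(OCOC)cc1O | intermediate
6 | racemic 4-allyl-5-(methoxymethoxy)-2-[1-(4-methylbenzenesulfonyl)ethyl]phenol | CC(c1cc(CC=C)c(OCOC)cc1O)S(=O)(=O)c1ccc(C)cc1 | intermediate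
7 | (2R,5R)-hexane-2,5-diol | C[C@@H](O)CC[C@@H](C)O | starting material
8 | (2R,5R)-hexane-2,5-diyl dimethanesulfonate | C[C@@H](OS(C)(=O)=O)CC[C@@H](C)OS(C)(=O)=O | intermediate
9 | (2S,5S)-2,5-dimethylthiolane | C[C@H]1CC[C@H](C)S1 | intermediate
10 | 3,4,5-trimethoxybenzyl bromide | COc1cc(CBr)cc(OC)c1OC | starting material
11 | (2S,5S)-2,5-dimethyl-1-(3,4,5-trimethoxybenzyl)thiolan-1-ium trifluoromethanesulfonate | C[C@H]1CC[C@H](C)[S+]1Cc1cc(OC)c(OC)c(OC)c1.[O-]S(=O)(=O)C(F)(F)F | intermediate
12 | o-quinone methide (E)-4-allyl-6-ethylidene-3-(methoxymethoxy)cyclohexa-2,4-dien-1-one, formed in situ | C/C=C1\C=C(CC=C)C(OCOC)=CC1=O | intermediate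
13 | (2S,5S)-2,5-dimethylthiolan-1-ium (3,4,5-trimethoxyphenyl)methylide, formed in situ | C[C@H]1CC[C@H](C)[S+]1[CH-]c1cc(OC)c(OC)c(OC)c1 | intermediate
14 | betaine 5-allyl-4-(methoxymethoxy)-2-[(1R,2S)-1-((2S,5S)-2,5-dimethylthiolan-1-ium-1-yl)-1-(3,4,5-trimethoxyphenyl)propan-2-yl]phenolate, formed in situ | C[C@@H](c1cc(CC=C)c(OCOC)cc1[O-])[C@H](c1cc(OC)c(OC)c(OC)c1)[S+]1[C@@H](C)CC[C@@H]1C | intermediate
15 | (2S,3S)-5-allyl-6-(methoxymethoxy)-3-methyl-2-(3,4,5-trimethoxyphenyl)-2,3-dihydro-1-benzofuran | C=CCc1cc2c(cc1OCOC)O[C@H](c1cc(OC)c(OC)c(OC)c1)[C@H]2C | intermediate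
16 | (2S,3S)-5-allyl-3-methyl-2-(3,4,5-trimethoxyphenyl)-2,3-dihydro-1-benzofuran-6-ol | C=CCc1cc2c(cc1O)O[C@H](c1cc(OC)c(OC)c(OC)c1)[C@H]2C | target

**Step count**
Total: 9 steps. Longest linear sequence: 6 steps (steps 1, 2, 3, 4, 8, 9); the sulfonium branch (steps 5–7) joins at step 8.

**Steps most likely to fail**

Step 8. Face discrimination at the ylide carbon by the sulfide may be incomplete, which erodes enantiomeric purity. The hindered ylide or the o-quinone methide may also be lost (dimerisation, tautomerisation to the vinylphenol) before they meet. The fallback sets out from 6 and 10. Tetrahydrothiophene, 10 and LiOTf should give the unhindered achiral salt 1-(3,4,5-trimethoxybenzyl)thiolan-1-ium trifluoromethanesulfonate F1. Under the conditions of step 8 its ylide, thiolan-1-ium (3,4,5-trimethoxyphenyl)methylide F2, adds to 12, and the racemic phenoxide sulfonium betaine F3 closes to the racemic trans ether. This racemate is 15 together with its mirror image, (2R,3R)-5-allyl-6-(methoxymethoxy)-3-methyl-2-(3,4,5-trimethoxyphenyl)-2,3-dihydro-1-benzofuran F4. Preparative chromatography on a chiral stationary phase removes F4, and the route is rejoined at 15.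

Step 4. The sulfinic acid may cleave the MOM acetal, or the very electron-rich hydroxybenzyl alcohol may condense with itself before sulfinate captures the cation. The fallback sets out from 5 and avoids acid altogether. TBSCl and imidazole (CH2Cl2, 0 °C) should silylate the phenol selectively to racemic 1-[5-allyl-2-(tert-butyldimethylsilyloxy)-4-(methoxymethoxy)phenyl]ethanol F5. Ac2O, Et3N and catalytic DMAP then give racemic 1-[5-allyl-2-(tert-butyldimethylsilyloxy)-4-(methoxymethoxy)phenyl]ethyl acetate F6. CsF, added together with Cs2CO3 and 11 in MeCN, removes the silyl group; the freed phenoxide expels acetate, a known fluoride-triggered route to o-quinone methides. The route is rejoined at 12, which goes on to 15 as in step 8.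

Step 2. Oxidative addition into the electron-rich bromide may be slow, and the allyl double bond may migrate into conjugation at the temperature needed. The fallback sets out from 2, carries bromine through as a spectator and introduces the allyl group last, when no aldehyde is present. MeMgBr as in step 3 should give racemic 4-bromo-2-(1-hydroxyethyl)-5-(methoxymethoxy)phenol F7. p-TolSO2H as in step 4 gives racemic 4-bromo-5-(methoxymethoxy)-2-[1-(4-methylbenzenesulfonyl)ethyl]phenol F8. Annulation with 11 as in step 8 proceeds through (E)-4-bromo-6-ethylidene-3-(methoxymethoxy)cyclohexa-2,4-dien-1-one F9 and the betaine 5-bromo-4-(methoxymethoxy)-2-[(1R,2S)-1-((2S,5S)-2,5-dimethylthiolan-1-ium-1-yl)-1-(3,4,5-trimethoxyphenyl)propan-2-yl]phenolate F10. It should give (2S,3S)-5-bromo-6-(methoxymethoxy)-3-methyl-2-(3,4,5-trimethoxyphenyl)-2,3-dihydro-1-benzofuran F11. Suzuki–Miyaura coupling of F11 with allylboronic acid pinacol ester (Pd(OAc)2, SPhos, K3PO4, THF–H2O, 60 °C) rejoins the route at 15.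

**Further compounds**
F1 | step 8 | 1-(3,4,5-trimethoxybenzyl)thiolan-1-ium trifluoromethanesulfonate | COc1cc(C[S+]2CCCC2)cc(OC)c1OC.[O-]S(=O)(=O)C(F)(F)F
F2 | step 8 | thiolan-1-ium (3,4,5-trimethoxyphenyl)methylide | COc1cc([CH-][S+]2CCCC2)cc(OC)c1OC
F3 | step 8 | racemic betaine 5-allyl-4-(methoxymethoxy)-2-[1-(thiolan-1-ium-1-yl)-1-(3,4,5-trimethoxyphenyl)propan-2-yl]phenolate, relative configuration as in 14, one enantiomer drawn | C[C@@H](c1cc(CC=C)c(OCOC)cc1[O-])[C@H](c1cc(OC)c(OC)c(OC)c1)[S+]1CCCC1
F4 | step 8 | (2R,3R)-5-allyl-6-(methoxymethoxy)-3-methyl-2-(3,4,5-trimethoxyphenyl)-2,3-dihydro-1-benzofuran | C=CCc1cc2c(cc1OCOC)O[C@@H](c1cc(OC)c(OC)c(OC)c1)[C@@H]2C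
F5 | step 4 | racemic 1-[5-allyl-2-(tert-butyldimethylsilyloxy)-4-(methoxymethoxy)phenyl]ethanol | CC(O)c1cc(CC=C)c(OCOC)cc1O[Si](C)(C)C(C)(C)C
F6 | step 4 | racemic 1-[5-allyl-2-(tert-butyldimethylsilyloxy)-4-(methoxymethoxy)phenyl]ethyl acetate | CC(OC(C)=O)c1cc(CC=C)c(OCOC)cc1O[Si](C)(C)C(C)(C)C
F7 | step 2 | racemic 4-bromo-2-(1-hydroxyethyl)-5-(methoxymethoxy)phenol | CC(O)c1cc(Br)c(OCOC)cc1O
F8 | step 2 | racemic 4-bromo-5-(methoxymethoxy)-2-[1-(4-methylbenzenesulfonyl)ethyl]phenol | CC(c1cc(Br)c(OCOC)cc1O)S(=O)(=O)c1ccc(C)cc1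
F9 | step 2 | (E)-4-bromo-6-ethylidene-3-(methoxymethoxy)cyclohexa-2,4-dien-1-one | C/C=C1\C=C(Br)C(OCOC)=CC1=O
F10 | step 2 | betaine 5-bromo-4-(methoxymethoxy)-2-[(1R,2S)-1-((2S,5S)-2,5-dimethylthiolan-1-ium-1-yl)-1-(3,4,5-trimethoxyphenyl)propan-2-yl]phenolate | C[C@@H](c1cc(Br)c(OCOC)cc1[O-])[C@H](c1cc(OC)c(OC)c(OC)c1)[S+]1[C@@H](C)CC[C@@H]1C
F11 | step 2 | (2S,3S)-5-bromo-6-(methoxymethoxy)-3-methyl-2-(3,4,5-trimethoxyphenyl)-2,3-dihydro-1-benzofuran | Brc1cc2c(cc1OCOC)O[C@H](c1cc(OC)c(OC)c(OC)c1)[C@H]2C
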